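**Retrosynthetic overview**
1. Piscisoflavone A (15) ⇐ global removal of three MOM ethers from isoflavone 14.
2. 14 ⇐ aryl-radical arylation–annulation: the aryl radical from B-ring iodide 13 adds to the α-carbon of o-hydroxyaryl enaminone 6, forming C3–C1′ and closing the pyranone ring (O1–C2) in the same step.
3. 13 ⇐ bis-MOM resorcinol by three successive directed ortho-metalations: C2 prenyl, then C4 oxygen (methylated), then C6 iodide.
4. 6 ⇐ resorcinol by C-acetylation, 4-O-MOM protection and DMF-DMA condensation.
5. Ring order: both benzene rings come intact from resorcinol; the pyranone is the only ring made, and it is made last, in the key step.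

Assumption: the target has no stereocentres and its only C=C carries two identical methyls, so it is a single achiral compound and no stereocontrol is needed.

Numbered compounds are the building blocks and intermediates; MOMCl, B(OMe)3/H2O2 and ICH2CH2I are treated as reagents and listed under "Reagents that add atoms".

**Fragment A (enaminone)**

Step 1
Reactants: 1 resorcinol; 2 acetic acid
Product: 3, 1-(2,4-dihydroxyphenyl)ethan-1-one
Conditions: AcOH, fused ZnCl2, 140–150 °C
Reagents that add atoms: acetic acid (2), CC(=O)O
Why: Nencki (Friedel–Crafts) C-acylation occurs at C4 of resorcinol, which is ortho/para to both hydroxyls.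

Step 2
Reactants: 3
Product: 4, 1-[2-hydroxy-4-(methoxymethoxy)phenyl]ethan-1-one
Conditions: MOMCl (1.1 equiv), K2CO3, acetone, 0 °C → rt
Reagents that add atoms: chloromethyl methyl ether (MOMCl), COCCl
Why: Williamson-type O-alkylation is selective for the 4-OH because the 2-OH is chelated to the ketone; this blocks O-methylation by DMF-DMA in the next step.

Step 3
Reactants: 4; 5 N,N-dimethylformamide dimethyl acetal (DMF-DMA)
Product: 6, (E)-3-(dimethylamino)-1-[2-hydroxy-4-(methoxymethoxy)phenyl]prop-2-en-1-one
Conditions: DMF-DMA (2 equiv), toluene, 90 °C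
Reagents that add atoms: DMF-DMA (5), COC(OC)N(C)C
Why: Enaminone condensation of the methyl ketone with the formamide acetal gives the thermodynamic E-isomer; the chelated 2-OH and the MOM ether are untouched.

**Fragment B (aryl iodide)**

Step 4
Reactants: 1 resorcinol
Product: 7, 1,3-bis(methoxymethoxy)benzene
Conditions: MOMCl (2.5 equiv), i-Pr2NEt, CH2Cl2, 0 °C → rt
Reagents that add atoms: MOMCl, COCCl
Why: Bis-O-alkylation installs two MOM ethers that serve as both protecting groups and ortho-metalation directors.

Step 5
Reactants: 7; 8 prenyl bromide (1-bromo-3-methylbut-2-ene)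
Product: 9, 1,3-bis(methoxymethoxy)-2-(3-methylbut-2-en-1-yl)benzene
Conditions: n-BuLi, THF, 0 °C → rt; CuBr·SMe2, −78 °C; then 8, −78 °C → rt
Reagents that add atoms: prenyl bromide (8), CC(C)=CCBr
Why: Directed ortho-metalation occurs at C2, flanked by both OMOM groups, and the aryl copper species alkylates prenyl bromide in the SN2 sense.

Step 6
Reactants: 9
Product: 10, 2,4-bis(methoxymethoxy)-3-(3-methylbut-2-en-1-yl)phenol
Conditions: n-BuLi, TMEDA, THF, −78 → 0 °C; B(OMe)3, −78 °C → rt; then 30% H2O2, aq NaOH, 0 °C (neutral work-up)
Reagents that add atoms: hydrogen peroxide, OO (the oxygen; boron from B(OMe)3, COB(OC)OC, is not retained)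
Why: With C2 blocked, directed ortho-metalation goes to C4 (equivalent to C6) next to an OMOM group, and borylation–oxidation turns the aryl-lithium into the phenol.

Step 7
Reactants: 10; 11 iodomethane
Product: 12, 1-methoxy-2,4-bis(methoxymethoxy)-3-(3-methylbut-2-en-1-yl)benzene
Conditions: MeI, K2CO3, DMF, rt
Reagents that add atoms: iodomethane (11), CI
Why: Williamson O-methylation of the only free phenol fixes the future 5′-OMe.

Step 8
Reactants: 12
Product: 13, 1-iodo-5-methoxy-2,4-bis(methoxymethoxy)-3-(3-methylbut-2-en-1-yl)benzene
Conditions: n-BuLi, TMEDA, THF, −78 → −20 °C; ICH2CH2I, −78 °C → rt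
Reagents that add atoms: 1,2-diiodoethane, ICCI (one iodine)
Why: Directed ortho-metalation goes ortho to OMOM (a stronger director than OMe), and 1,2-diiodoethane iodinates the aryl-lithium without exposing the prenyl alkene to free I2.

**Union and completion**

Step 9 (key step)
Reactants: 6 (1.5 equiv); 13
Product: 14, 3-[5-methoxy-2,4-bis(methoxymethoxy)-3-(3-methylbut-2-en-1-yl)phenyl]-7-(methoxymethoxy)-4H-chromen-4-one
Conditions: 10-phenylphenothiazine (PTH, 10 mol%), K2HPO4 (2 equiv), degassed DMSO, 390 nm LEDs, rt
Reagents that add atoms: none
Why: Proposed new method: excited PTH (E* ≈ −2.1 V) cleaves the C–I bond of 13 to the aryl radical, which adds to the nucleophilic α-carbon of enaminone 6 to give an α-amino radical; PTH•+ oxidises this to the iminium ion, the A-ring 2-OH closes onto it and Me2NH is lost to give the chromone (the B-ring oxygens are MOM-capped, so no benzofuran can form); the closest known reactions are the visible-light arylation–annulation of o-hydroxyaryl enaminones with arenediazonium salts to give isoflavones and the PTH-catalysed redox-neutral C–H arylation of pyrroles with aryl iodides.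

Step 10
Reactants: 14
Product: 15, Piscisoflavone A, 7-hydroxy-3-[2,4-dihydroxy-5-methoxy-3-(3-methylbut-2-en-1-yl)phenyl]-4H-chromen-4-one
Conditions: 3 M aq HCl–MeOH (1:4), 45 °C, stopped at full conversion
Reagents that add atoms: none
Why: Mild acid-catalysed acetal hydrolysis removes all three MOM ethers; the aryl methyl ether, chromone and prenyl group survive when temperature and time are kept low.

**Compound list**
1 | resorcinol | Oc1cccc(O)c1 | starting material
2 | acetic acid | CC(=O)O | starting material
3 | 1-(2,4-dihydroxyphenyl)ethan-1-one | CC(=O)c1ccc(O)cc1O | intermediate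
4 | 1-[2-hydroxy-4-(methoxymethoxy)phenyl]ethan-1-one | CC(=O)c1ccc(OCOC)cc1O | intermediate
5 | N,N-dimethylformamide dimethyl acetal | COC(OC)N(C)C | starting material
6 | (E)-3-(dimethylamino)-1-[2-hydroxy-4-(methoxymethoxy)phenyl]prop-2-en-1-one | CN(C)/C=C/C(=O)c1ccc(OCOC)cc1O | intermediate
7 | 1,3-bis(methoxymethoxy)benzene | COCOc1cccc(OCOC)c1 | intermediate
8 | prenyl bromide (1-bromo-3-methylbut-2-ene) | CC(C)=CCBr | starting material
9 | 1,3-bis(methoxymethoxy)-2-(3-methylbut-2-en-1-yl)benzene | COCOc1cccc(OCOC)c1CC=C(C)C | intermediate
10 | 2,4-bis(methoxymethoxy)-3-(3-methylbut-2-en-1-yl)phenol | COCOc1ccc(O)c(OCOC)c1CC=C(C)C | intermediate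
11 | iodomethane | CI | starting material
12 | 1-methoxy-2,4-bis(methoxymethoxy)-3-(3-methylbut-2-en-1-yl)benzene | COCOc1ccc(OC)c(OCOC)c1CC=C(C)C | intermediate
13 | 1-iodo-5-methoxy-2,4-bis(methoxymethoxy)-3-(3-methylbut-2-en-1-yl)benzene | COc1cc(I)c(OCOC)c(CC=C(C)C)c1OCOC | intermediate
14 | 3-[5-methoxy-2,4-bis(methoxymethoxy)-3-(3-methylbut-2-en-1-yl)phenyl]-7-(methoxymethoxy)-4H-chromen-4-one | COCOc1ccc2c(c1)occ(-c1cc(OC)c(OCOC)c(CC=C(C)C)c1OCOC)c2=O | intermediate
15 | Piscisoflavone A | COc1cc(-c2coc3cc(O)ccc3c2=O)c(O)c(CC=C(C)C)c1O | target

**Totals**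
Total step count: 10 (3 for fragment A, 5 for fragment B, 2 after union).
Longest linear sequence: 7 steps (4 → 5 → 6 → 7 → 8 → 9 → 10, from resorcinol).

**Three steps most likely to fail**
1. Step 9.
   - Risks: the electron-rich aryl iodide is slow to reduce; the aryl radical can abstract H from its ortho OCH2OMe (1,5-H transfer), giving back arene 12; the enaminone absorbs near 390 nm and competes for light.
   - Fallback: make the same C–C bond by a photostimulated SRN1 reaction of 13 with the potassium enolate of ketone 4 (KOt-Bu, liquid NH3, hν) to give the 2-hydroxydeoxybenzoin, then close the pyranone with DMF-DMA (one extra step).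
2. Step 6 (the same risk applies to Step 8).
   - Risk: lateral lithiation at the benzylic/allylic CH2 of the prenyl group instead of the ring.
   - Fallback: put the C4 oxygen in before the prenyl group. Resorcinol → 2,4-dihydroxybenzaldehyde (Vilsmeier) → bis-MOM ether → Dakin oxidation → O-methylation gives 1-methoxy-2,4-bis(methoxymethoxy)benzene. A single metalation between the two OMOM groups then introduces prenyl to give 12, and the iodide is installed with NIS instead of by lithiation.
3. Step 10.
   - Risk: acid-catalysed cyclisation of the 3′-prenyl group onto the 2′- or 4′-OH to give a 2,2-dimethylchroman.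
   - Fallback: run the whole route with SEM ethers in place of MOM (same directed-metalation behaviour) and unmask with fluoride (TBAF, DMPU), so the prenylated resorcinol never sees acid.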